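## Structural features

The molecule consists of two six-membered rings joined by a single CH2 group. Ring A is a fully substituted 4-hydroxy-2H-pyran-2-one (O1, lactone carbonyl C2, C3 carrying the bridge, C4 hydroxyl, C5 methyl, C6 ethyl). Ring B is a pentasubstituted benzene (C1' carrying the bridge, C2' methoxy, C3' hydrogen, C4' hydroxyl, C5' acyl, C6' hydroxyl). The only stereocentre is the α-carbon of the C5' 2-methylbutanoyl ketone (R); it has no stereogenic neighbour, so it must be brought in intact from the chiral pool and then kept from enolising. That centre is the most fragile element (base or strong Lewis acid can epimerise it), followed by the CH2 bridge between two enol-type rings, which can ionise towards a quinone methide under forcing acid or base, and by the electron-rich, oxidisable ring B. The real difficulty is selectivity on ring B: three oxygens must end as one methyl ether and two free hydroxyls, and the acyl group must enter at C5', between the two hydroxyls, although C3' is equally electron-rich. Ring A becomes simple once the C3–C4 bond is recognised as the link between the bridge-bearing carbon and the hydroxylated carbon: C3 is the α-carbon of a 3-arylpropanoic acid, C4 is the ester carbon of a 2-methyl-3-oxopentanoate, and the two are already tied through the enol oxygen O1. The key step closes exactly this bond.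

## Logic of the disconnections

19 to 18: the O–CH2Ph bond at C4' is cut. The last step should be neutral and touch nothing else, and the C4' oxygen has to stay masked until the acyl group is in place so that only the C6' hydroxyl can direct. The gain is a clean differentiation of the two phenolic oxygens. The demand is that hydrogenolysis spares the aryl ketone, ring A and the stereocentre.

18 to 15 and 16 (through 17): the C5'–C(=O) bond is cut. This brings the only stereocentre in as late as possible, after every strongly basic operation, and from a purchasable acid. 15 is achiral and lacks the ketone. The forward step must acylate C5' and not C3' and must not erode configuration; this is met by making the C6' hydroxyl the only free phenol, whose single free ortho position is C5'.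

15 to 14: the O–CH2OCH3 bond at C6' is cut. This oxygen must be masked while the propanoyl unit is an activated ester, because a free ortho phenol would close a six-membered lactone onto it, and it must later be unmasked beside the benzyl ether. The forward step may use only mild acid.

14 to 13 (key step): the C3–C4 bond of ring A is cut. Ring A opens to an acyclic enol ester whose two halves are an arylpropanoic acid and a purchasable keto ester. The bridge CH2 becomes the β-carbon of the acid, so no separate ring-joining step exists. The forward step needs the Z geometry, at least two equivalents of base, and cyclisation that is faster than fragmentation of the ester enolate.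

13 to 9 and 10 (through 11 and 12): the acyl C2–O1 bond is cut. This is an ester bond, and 10 supplies O1, C4, C5 and C6 with the methyl and ethyl groups in place. The forward step must acylate the enolate at oxygen, not carbon, with the acyloxy group cis to the ester.

9 to 5 and 6 (through 7 and 8): the bond between the bridge carbon and the future C3 is cut; C3 and C2 come from 6 with loss of one carboxyl. The aldehyde carbon of 5 becomes the bridge. The forward reduction must avoid catalytic hydrogenation (benzyl ether) and strong acid (acetal).

5 to 4 to 3 to 1: the two O-protecting bonds and the C1'–CHO bond are cut. The hydrogen bond from the ortho hydroxyl to the formyl group differentiates the two hydroxyls of 3 without extra steps, and 1 already carries the C2' methyl ether. The forward formylation must enter between OH and OMe rather than between the two hydroxyls; 3 is also purchasable, which would save one step.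

## Other disconnections considered

Alternative 1: The cut removes the C4'–O and C5'–C(=O) bonds together, turning the ortho-hydroxyaryl ketone into a C4'–C5' aryne and acid 16. In the forward step CsF desilylates the silyl triflate A1 (ring A capped as its MOM enol ether, C6' as MOM ether). The carboxylate oxygen of 16 should add at C4', meta to the C6' alkoxy group, and the aryl anion left at C5' attacks the ester carbonyl. Opening of the four-membered adduct gives A2, the bis-MOM ether of the target.
- In its favour: the positions of hydroxyl and acyl are fixed by aryne polarisation without any Lewis acid. The C4' hydroxyl is created, not deprotected, so no benzyl ether or hydrogenolysis is needed. 16 is used as the free acid. On regiocontrol of the acyl group this plan is the better one.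
- Against it: A1 is a pentasubstituted arene with adjacent silyl and triflate groups that would have to be installed on a crowded ring after ring A exists, and the plan does not say how ring A is made. Simple O–H addition (protonation of the aryl anion, giving an aryl ester) competes with C–C bond formation. Hot fluoride and a transient aryl anion next to the α-C–H threaten configuration about as much as the Lewis acid does in step 8, so the two plans are equal on that point. Two acetals must then be removed with acid.
- Step economy: clearly worse, since A1 would need several extra steps against three operations after ring closure in the chosen plan.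

Alternative 2: The cut dismantles ring B at C6'–C1', C2'–C3' and C6'–C5'. In the forward step 3-ethoxycyclobut-2-en-1-one A3 is heated with the methoxyalkyne A4. Electrocyclic opening to a vinylketene, [2+2] addition to the alkyne, four-electron opening of the new cyclobutenone, six-electron closure and tautomerisation should give phenol A5.
- In its favour: the oxygen pattern is dictated by the connectivity of the partners, so there is no regiochemical question as in step 1 (better on that point). The C6' hydroxyl emerges free and already distinguished from C4', which is what the later directed acylation needs (equal or better). The cascade is thermal and metal-free.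
- Against it: ring B with the correct oxygens can be bought as 1, so building it de novo costs the syntheses of A3 and the sensitive A4. C4' emerges as an ethyl ether, which cannot be cleaved selectively beside the C2' methyl ether, a structural flaw unless another 3-substituent is used on the cyclobutenone. The silyloxypropyl chain must still be deprotected and oxidised to reach an acid of the type of 9, and ring A and the acyl group remain to be made.
- Step economy: far worse.

Alternative 3: The cut opens ring A at C4–C5 and O1–C2. In the forward step the arylmethylmalonyl dichloride A6 acylates the enol carbon of pentan-3-one A7, and the second acyl chloride captures the enol oxygen of the resulting diketone to give A8, the C4',C6'-dibenzyl ether of the target.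
- In its favour: it is convergent and forms two ring bonds in one operation, against one in the chosen key step (better bond economy). A7 is symmetrical, so there is no regiochemistry and no enol-ester geometry to control (better on that point), and no strong base is used.
- Against it: A6 carries the α-stereocentre of the aryl ketone through acid chloride formation and a hot, HCl-releasing condensation, and the aryl ketone is itself enolisable and can compete with A7. Benzyl ethers ortho to a ketone are exposed to HCl. The acylation of ring B would have to precede ring closure with both phenols benzylated, so the C5'/C3' question returns without a directing hydroxyl.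
- Step economy: about equal to the chosen plan, but the stereocentre would be exposed to the harshest steps, whereas the chosen plan introduces it after them.

Key step: step 6

Assumption: 16 is purchased enantiomerically pure, since no later step could correct its configuration; atom labels follow the numbering used under "Structural features".

## Route

Step 1  
Reactants: 1 5-methoxyresorcinol (5-methoxybenzene-1,3-diol)  
Product: 3 2,4-dihydroxy-6-methoxybenzaldehyde, via aryl iminium chloride 2 (not isolated)  
Conditions: POCl3, DMF, MeCN, 0 °C → rt; then H2O, 50 °C  
Reagents that add atoms: N,N-dimethylformamide, CN(C)C=O; water, O  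
Why: Vilsmeier–Haack formylation; the chloroiminium ion should attack the position para to one hydroxyl and ortho to the other (flanked by OH and OMe) in preference to the position between the two hydroxyls, and the iminium salt 2 is hydrolysed to the aldehyde; any regioisomer is removed here by crystallisation.

Step 2  
Reactants: 3 2,4-dihydroxy-6-methoxybenzaldehyde  
Product: 4 4-(benzyloxy)-2-hydroxy-6-methoxybenzaldehyde  
Conditions: BnBr (1.05 equiv), K2CO3, acetone, rt → 40 °C  
Reagents that add atoms: benzyl bromide, BrCc1ccccc1  
Why: Williamson etherification; the 2-hydroxyl is held in a hydrogen bond to the formyl group and is the weaker nucleophile, so one equivalent of benzyl bromide with mild base should alkylate the more acidic 4-hydroxyl selectively.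

Step 3  
Reactants: 4 4-(benzyloxy)-2-hydroxy-6-methoxybenzaldehyde  
Product: 5 4-(benzyloxy)-2-methoxy-6-(methoxymethoxy)benzaldehyde  
Conditions: MOMCl, i-Pr2NEt, CH2Cl2, 0 °C → rt  
Reagents that add atoms: chloromethyl methyl ether, COCCl  
Why: O-alkylation of the remaining chelated phenol to the MOM acetal, which blocks lactonisation of the future C6' oxygen onto the propanoyl unit and is orthogonal to the benzyl ether.

Step 4  
Reactants: 5 4-(benzyloxy)-2-methoxy-6-(methoxymethoxy)benzaldehyde; 6 Meldrum's acid (2,2-dimethyl-1,3-dioxane-4,6-dione)  
Product: 9 3-[4-(benzyloxy)-2-methoxy-6-(methoxymethoxy)phenyl]propanoic acid, via arylidene Meldrum's acid 7 (not isolated), via benzyl Meldrum's acid 8 (not isolated)  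
Conditions: Hantzsch ester, L-proline (cat.), EtOH, rt; then pyridine–H2O (10:1), 100 °C; citric acid work-up  
Reagents that add atoms: water, O  
Why: Knoevenagel condensation with in situ conjugate transfer hydrogenation from the Hantzsch ester gives 8, and hydrolysis in wet pyridine followed by loss of CO2 gives the acid; neither hydrogenation catalyst nor strong acid is used, so the benzyl ether and the MOM acetal should survive.

Step 5  
Reactants: 9 3-[4-(benzyloxy)-2-methoxy-6-(methoxymethoxy)phenyl]propanoic acid; 10 methyl 2-methyl-3-oxopentanoate  
Product: 13 methyl (2Z)-3-({3-[4-(benzyloxy)-2-methoxy-6-(methoxymethoxy)phenyl]propanoyl}oxy)-2-methylpent-2-enoate, via arylpropanoyl chloride 11 (not isolated), via sodium enolate 12 (not isolated)  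
Conditions: 9, Me2C=C(Cl)NMe2, CH2Cl2, 0 °C → rt; 10, NaH, THF, 0 °C; then combine, 0 °C  
Reagents that add atoms: none  
Why: O-acylation of a β-keto ester enolate; the sodium ion holds the enolate oxygen and the ester carbonyl in a U-shaped chelate, so acylation at oxygen should give the Z enol ester, and the fully substituted α-carbon disfavours C-acylation; the α-chloroenamine makes the acid chloride without HCl (safe for the MOM acetal), and both ring positions ortho to the chain are blocked against indanone formation.

Step 6  
Reactants: 13 methyl (2Z)-3-({3-[4-(benzyloxy)-2-methoxy-6-(methoxymethoxy)phenyl]propanoyl}oxy)-2-methylpent-2-enoate  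
Product: 14 3-{[4-(benzyloxy)-2-methoxy-6-(methoxymethoxy)phenyl]methyl}-6-ethyl-4-hydroxy-5-methyl-2H-pyran-2-one  
Conditions: LiN(SiMe3)2 (2.5 equiv), THF, −78 °C, slow addition of 13, then −78 → −20 °C; 1 M HCl (aq), 0 °C  
Reagents that add atoms: none  
Why: Intramolecular Claisen (Dieckmann-type) condensation: LiN(SiMe3)2 removes a proton from the CH2 next to the acyloxy carbonyl, and the carbon of the resulting lithium ester enolate (future C3) adds to the methyl ester carbonyl (future C4) that the Z double bond holds on the same side. Collapse of the tetrahedral adduct expels methoxide and gives the 3-substituted pyran-2,4-dione, which the second equivalent of base at once converts into the delocalised pyranone enolate; this irreversible deprotonation drives the sequence, and acid releases 14. The closest known reactions are the base-induced ring closure of methyl O-acylsalicylates to 3-substituted 4-hydroxycoumarins and of acyloxy esters to tetronic acids and dihydropyranones; an open-chain enol ester is the same reaction type on a less rigid tether. Ring A closes in the 6-exo-trig mode, the attacked C=O lying outside the new ring. No stereocentre is formed. Cyclisation must outrun β-elimination of the enolate to a ketene plus the enolate of 10, and methoxide attack on unreacted enol ester: running 13 into excess base at −78 °C keeps every molecule enolised and cold, and the Z geometry set in step 5 keeps the electrophile within bonding distance. Regiochemistry is not in question, because O1, C5 (methyl) and C6 (ethyl) are already assembled in 13 and only C3–C4 remains to be made. The MOM acetal, the benzyl ether and the aryl methyl ether carry no acidic C–H and are inert to the amide base.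

Step 7  
Reactants: 14 3-{[4-(benzyloxy)-2-methoxy-6-(methoxymethoxy)phenyl]methyl}-6-ethyl-4-hydroxy-5-methyl-2H-pyran-2-one  
Product: 15 3-{[4-(benzyloxy)-2-hydroxy-6-methoxyphenyl]methyl}-6-ethyl-4-hydroxy-5-methyl-2H-pyran-2-one  
Conditions: HCl (1.25 M in MeOH), rt → 40 °C  
Reagents that add atoms: none  
Why: Acid-catalysed acetal exchange (MOM cleavage) in methanol, which traps the formaldehyde unit as dimethoxymethane and keeps it from hydroxymethylating the electron-rich ring; the benzyl ether, the methyl ether and ring A are stable to dilute methanolic HCl.

Step 8  
Reactants: 15 3-{[4-(benzyloxy)-2-hydroxy-6-methoxyphenyl]methyl}-6-ethyl-4-hydroxy-5-methyl-2H-pyran-2-one; 16 (2R)-2-methylbutanoic acid  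
Product: 18 3-({4-(benzyloxy)-2-hydroxy-6-methoxy-3-[(2R)-2-methylbutanoyl]phenyl}methyl)-6-ethyl-4-hydroxy-5-methyl-2H-pyran-2-one, via (2R)-2-methylbutanoyl chloride 17 (not isolated)  
Conditions: 16, (COCl)2, DMF (cat.), CH2Cl2, 0 °C → rt, concentrate; 15, TiCl4 (2.5 equiv), CH2Cl2, −20 °C, then 17 (1.5 equiv), −20 → 0 °C; 1 M HCl (aq), then NaHCO3 (aq)–MeOH, rt  
Reagents that add atoms: none  
Why: Ortho-selective Friedel–Crafts acylation of a titanium phenoxide (an in situ Fries-type C-acylation): the C6' oxygen–titanium unit binds the acyl chloride and delivers it through a six-membered transition state to C5', its only free ortho position, while C3' is para and out of reach; the stereocentre comes unchanged from 16 (no base, low temperature), and any ester formed at the ring A oxygen is an activated enol ester that the bicarbonate treatment removes.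

Step 9  
Reactants: 18 3-({4-(benzyloxy)-2-hydroxy-6-methoxy-3-[(2R)-2-methylbutanoyl]phenyl}methyl)-6-ethyl-4-hydroxy-5-methyl-2H-pyran-2-one  
Product: 19 3-({2,4-dihydroxy-6-methoxy-3-[(2R)-2-methylbutanoyl]phenyl}methyl)-6-ethyl-4-hydroxy-5-methyl-2H-pyran-2-one (target, CNP0199908.1)  
Conditions: H2 (1 atm), Pd/C, EtOAc, rt  
Reagents that add atoms: none  
Why: Hydrogenolysis of the aryl benzyl ether under neutral conditions; the hydrogen-bonded aryl ketone and the fully substituted double bonds of ring A are slow to reduce at atmospheric pressure, and the α-stereocentre is not exposed to acid or base.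

## Compound list

1 | 5-methoxyresorcinol (5-methoxybenzene-1,3-diol) | COc1cc(O)cc(O)c1 | starting material  
2 | [(2,4-dihydroxy-6-methoxyphenyl)methylidene]dimethylazanium chloride | COc1cc(O)cc(O)c1C=[N+](C)C.[Cl-] | intermediate (not isolated)  
3 | 2,4-dihydroxy-6-methoxybenzaldehyde | COc1cc(O)cc(O)c1C=O | intermediate  
4 | 4-(benzyloxy)-2-hydroxy-6-methoxybenzaldehyde | COc1cc(OCc2ccccc2)cc(O)c1C=O | intermediate  
5 | 4-(benzyloxy)-2-methoxy-6-(methoxymethoxy)benzaldehyde | COCOc1cc(OCc2ccccc2)cc(OC)c1C=O | intermediate  
6 | Meldrum's acid (2,2-dimethyl-1,3-dioxane-4,6-dione) | CC1(C)OC(=O)CC(=O)O1 | starting material  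
7 | 5-{[4-(benzyloxy)-2-methoxy-6-(methoxymethoxy)phenyl]methylidene}-2,2-dimethyl-1,3-dioxane-4,6-dione | COCOc1cc(OCc2ccccc2)cc(OC)c1C=C1C(=O)OC(C)(C)OC1=O | intermediate (not isolated)  
8 | 5-{[4-(benzyloxy)-2-methoxy-6-(methoxymethoxy)phenyl]methyl}-2,2-dimethyl-1,3-dioxane-4,6-dione | COCOc1cc(OCc2ccccc2)cc(OC)c1CC1C(=O)OC(C)(C)OC1=O | intermediate (not isolated)  
9 | 3-[4-(benzyloxy)-2-methoxy-6-(methoxymethoxy)phenyl]propanoic acid | COCOc1cc(OCc2ccccc2)cc(OC)c1CCC(=O)O | intermediate  
10 | methyl 2-methyl-3-oxopentanoate (racemic, enolisable centre) | CCC(=O)C(C)C(=O)OC | starting material  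
11 | 3-[4-(benzyloxy)-2-methoxy-6-(methoxymethoxy)phenyl]propanoyl chloride | COCOc1cc(OCc2ccccc2)cc(OC)c1CCC(=O)Cl | intermediate (not isolated)  
12 | sodium (2Z)-1-methoxy-2-methyl-1-oxopent-2-en-3-olate | CC/C([O-])=C(\C)C(=O)OC.[Na+] | intermediate (not isolated)  
13 | methyl (2Z)-3-({3-[4-(benzyloxy)-2-methoxy-6-(methoxymethoxy)phenyl]propanoyl}oxy)-2-methylpent-2-enoate | CC/C(OC(=O)CCc1c(OC)cc(OCc2ccccc2)cc1OCOC)=C(\C)C(=O)OC | intermediate  
14 | 3-{[4-(benzyloxy)-2-methoxy-6-(methoxymethoxy)phenyl]methyl}-6-ethyl-4-hydroxy-5-methyl-2H-pyran-2-one | CCc1oc(=O)c(Cc2c(OC)cc(OCc3ccccc3)cc2OCOC)c(O)c1C | intermediate  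
15 | 3-{[4-(benzyloxy)-2-hydroxy-6-methoxyphenyl]methyl}-6-ethyl-4-hydroxy-5-methyl-2H-pyran-2-one | CCc1oc(=O)c(Cc2c(OC)cc(OCc3ccccc3)cc2O)c(O)c1C | intermediate  
16 | (2R)-2-methylbutanoic acid | CC[C@@H](C)C(=O)O | starting material  
17 | (2R)-2-methylbutanoyl chloride | CC[C@@H](C)C(=O)Cl | intermediate (not isolated)  
18 | 3-({4-(benzyloxy)-2-hydroxy-6-methoxy-3-[(2R)-2-methylbutanoyl]phenyl}methyl)-6-ethyl-4-hydroxy-5-methyl-2H-pyran-2-one | CCc1oc(=O)c(Cc2c(OC)cc(OCc3ccccc3)c(C(=O)[C@H](C)CC)c2O)c(O)c1C | intermediate  
19 | 3-({2,4-dihydroxy-6-methoxy-3-[(2R)-2-methylbutanoyl]phenyl}methyl)-6-ethyl-4-hydroxy-5-methyl-2H-pyran-2-one | CCc1oc(=O)c(Cc2c(OC)cc(O)c(C(=O)[C@H](C)CC)c2O)c(O)c1C | target  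

## Step count and least certain steps

Total step count: 9. Longest linear sequence: 9 steps (1 to 19); 6, 10 and 16 enter as purchased compounds in steps 4, 5 and 8.

**Step 6 (key step).** The most likely failure is fragmentation of the lithium ester enolate by β-elimination into a ketene and the enolate of 10, because the leaving group is a stabilised enolate. Cleavage of not yet enolised enol ester by the liberated methoxide is a second risk; both would return acyclic material instead of ring A. Fallback, which forms the C3–CH2 bond instead of C3–C4: set out from 5. 6-Ethyl-4-hydroxy-5-methyl-2H-pyran-2-one F1, obtainable in one step from pentan-3-one and propanedioyl dichloride, is condensed at its free C3 with 5 (L-proline cat., EtOH). This gives 3-{[4-(benzyloxy)-2-methoxy-6-(methoxymethoxy)phenyl]methylidene}-6-ethyl-5-methyl-2H-pyran-2,4(3H)-dione F2, which Hantzsch ester reduces in the same flask. The route is rejoined at 14.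

**Step 8.** The most likely failures are partial loss of configuration through reversible acylium–ketene formation from 17 under stoichiometric TiCl4, cleavage of the C4' benzyl ether by the Lewis acid with benzyl transfer to the ring, and some acylation at C3' by non-coordinated acylium. Fallback, which separates C–O from C–C bond formation and avoids both the acid chloride and stoichiometric chlorotitanium: set out from 15.
- Both acidic hydroxyls are esterified with 16 (N,N'-diisopropylcarbodiimide, 4-dimethylaminopyridine cat., CH2Cl2) to give 3-{[4-(benzyloxy)-2-methoxy-6-{[(2R)-2-methylbutanoyl]oxy}phenyl]methyl}-6-ethyl-5-methyl-2-oxo-2H-pyran-4-yl (2R)-2-methylbutanoate F3.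
- A Fries rearrangement catalysed by Sc(OTf)3 moves the aryl ester acyl group to the adjacent C5' and gives 3-({4-(benzyloxy)-2-hydroxy-6-methoxy-3-[(2R)-2-methylbutanoyl]phenyl}methyl)-6-ethyl-5-methyl-2-oxo-2H-pyran-4-yl (2R)-2-methylbutanoate F4.
- NaHCO3 in MeOH removes the activated ring A ester, and the route is rejoined at 18.

**Step 5.** The most likely failures are acylation at the α-carbon of the enolate (a quaternary tricarbonyl compound) and formation of the E enol ester if the sodium chelate is broken; the E isomer cannot cyclise in step 6. Fallback, acyl transfer to a preformed O-silyl enol ether: set out from 9 and 10. Methyl (2Z)-2-methyl-3-[(trimethylsilyl)oxy]pent-2-enoate F5 (from 10, NaH, Me3SiCl; silylation can only occur at oxygen) and 3-[4-(benzyloxy)-2-methoxy-6-(methoxymethoxy)phenyl]propanoyl fluoride F6 (from 9, cyanuric fluoride, pyridine) are combined with a catalytic fluoride source. The desilylated enolate should be acylated at oxygen by the acyl fluoride, and the route is rejoined at 13.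

**Step 4.** The most likely failure is sluggish condensation of the doubly ortho-substituted, electron-rich aldehyde, with loss of the MOM acetal if the acid work-up is too strong (the freed phenol would then lactonise). Fallback, olefination and reduction in place of the Meldrum's acid sequence: set out from 5.
- Horner–Wadsworth–Emmons reaction with trimethyl phosphonoacetate (NaH, THF) gives methyl (2E)-3-[4-(benzyloxy)-2-methoxy-6-(methoxymethoxy)phenyl]prop-2-enoate F7.
- Conjugate reduction with NaBH4 and NiCl2·6H2O in MeOH, which spares the benzyl ether, gives methyl 3-[4-(benzyloxy)-2-methoxy-6-(methoxymethoxy)phenyl]propanoate F8.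
- LiOH in THF–H2O saponifies the ester, and the route is rejoined at 9.

**Step 9.** The most likely failure is over-reduction on prolonged exposure, either hydrogenolysis of the benzylic ketone C=O or saturation of the C5=C6 bond of ring A. Fallback, Lewis-acid dealkylation in place of hydrogenation: set out from 18 and treat with BCl3 and pentamethylbenzene in CH2Cl2 at −78 °C. The benzyl group ortho to the ketone is removed through chelation and the benzyl cation is trapped by the scavenger; the route is rejoined at 19 and no new compound is made (F0).

## Further compounds

F1 | step 6 | 6-ethyl-4-hydroxy-5-methyl-2H-pyran-2-one | CCc1oc(=O)cc(O)c1C  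
F2 | step 6 | 3-{[4-(benzyloxy)-2-methoxy-6-(methoxymethoxy)phenyl]methylidene}-6-ethyl-5-methyl-2H-pyran-2,4(3H)-dione | CCC1=C(C)C(=O)C(=Cc2c(OC)cc(OCc3ccccc3)cc2OCOC)C(=O)O1  
F3 | step 8 | 3-{[4-(benzyloxy)-2-methoxy-6-{[(2R)-2-methylbutanoyl]oxy}phenyl]methyl}-6-ethyl-5-methyl-2-oxo-2H-pyran-4-yl (2R)-2-methylbutanoate | CCc1oc(=O)c(Cc2c(OC)cc(OCc3ccccc3)cc2OC(=O)[C@H](C)CC)c(OC(=O)[C@H](C)CC)c1C  
F4 | step 8 | 3-({4-(benzyloxy)-2-hydroxy-6-methoxy-3-[(2R)-2-methylbutanoyl]phenyl}methyl)-6-ethyl-5-methyl-2-oxo-2H-pyran-4-yl (2R)-2-methylbutanoate | CCc1oc(=O)c(Cc2c(OC)cc(OCc3ccccc3)c(C(=O)[C@H](C)CC)c2O)c(OC(=O)[C@H](C)CC)c1C  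
F5 | step 5 | methyl (2Z)-2-methyl-3-[(trimethylsilyl)oxy]pent-2-enoate | CC/C(O[Si](C)(C)C)=C(\C)C(=O)OC  
F6 | step 5 | 3-[4-(benzyloxy)-2-methoxy-6-(methoxymethoxy)phenyl]propanoyl fluoride | COCOc1cc(OCc2ccccc2)cc(OC)c1CCC(=O)F  
F7 | step 4 | methyl (2E)-3-[4-(benzyloxy)-2-methoxy-6-(methoxymethoxy)phenyl]prop-2-enoate | COCOc1cc(OCc2ccccc2)cc(OC)c1/C=C/C(=O)OC  
F8 | step 4 | methyl 3-[4-(benzyloxy)-2-methoxy-6-(methoxymethoxy)phenyl]propanoate | COCOc1cc(OCc2ccccc2)cc(OC)c1CCC(=O)OC  
F0 | step 9 | none | none  
A1 | alternative 1 | 4-{[6-ethyl-4-(methoxymethoxy)-5-methyl-2-oxo-2H-pyran-3-yl]methyl}-5-methoxy-3-(methoxymethoxy)-2-(trimethylsilyl)phenyl trifluoromethanesulfonate | CCc1oc(=O)c(Cc2c(OC)cc(OS(=O)(=O)C(F)(F)F)c([Si](C)(C)C)c2OCOC)c(OCOC)c1C  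
A2 | alternative 1 | 6-ethyl-3-({4-hydroxy-6-methoxy-2-(methoxymethoxy)-3-[(2R)-2-methylbutanoyl]phenyl}methyl)-4-(methoxymethoxy)-5-methyl-2H-pyran-2-one | CCc1oc(=O)c(Cc2c(OC)cc(O)c(C(=O)[C@H](C)CC)c2OCOC)c(OCOC)c1C  
A3 | alternative 2 | 3-ethoxycyclobut-2-en-1-one | CCOC1=CC(=O)C1  
A4 | alternative 2 | tert-butyl[(5-methoxypent-4-yn-1-yl)oxy]dimethylsilane | COC#CCCCO[Si](C)(C)C(C)(C)C  
A5 | alternative 2 | 2-[3-(tert-butyldimethylsilyloxy)propyl]-5-ethoxy-3-methoxyphenol | CCOc1cc(O)c(CCCO[Si](C)(C)C(C)(C)C)c(OC)c1  
A6 | alternative 3 | 2-({2,4-bis(benzyloxy)-6-methoxy-3-[(2R)-2-methylbutanoyl]phenyl}methyl)propanedioyl dichloride | CC[C@@H](C)C(=O)c1c(OCc2ccccc2)cc(OC)c(CC(C(=O)Cl)C(=O)Cl)c1OCc1ccccc1  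
A7 | alternative 3 | pentan-3-one | CCC(=O)CC  
A8 | alternative 3 | 3-({2,4-bis(benzyloxy)-6-methoxy-3-[(2R)-2-methylbutanoyl]phenyl}methyl)-6-ethyl-4-hydroxy-5-methyl-2H-pyran-2-one | CCc1oc(=O)c(Cc2c(OC)cc(OCc3ccccc3)c(C(=O)[C@H](C)CC)c2OCc2ccccc2)c(O)c1C  
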